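Labels: the isoflavan has ring A (7-oxygenated benzo ring), ring C (O1, C2, C3, C4, C4a, C8a) and ring B (3-aryl). The flavanone has ring D (phloroglucinol ring, bonded through its C6 to isoflavan C4), ring E (pyranone) and ring F (4-hydroxyphenyl).
Enabling feature: isoflavan C4 is a benzylic carbon of ring A and lies ortho to C8a, the carbon that bears O1. The chain O1–C8a–C4a–C4 is therefore a hidden ortho-quinone methide, and C2–C3 with ring B is a hidden arylacetic acid whose carboxyl carbon is C2.
Cuts in retrosynthetic order: flavanone C2–ring F; ring E back to an acetyl group on ring D; the para C–O bond of ring D (carried as C–Br); C2 back to a lactone carbonyl; C3–C4 together with O1–C2; last C4–ring D.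
Forward: a ring D Grignard reagent is joined to the ring A aldehyde and the adduct is dehydrated to the quinone methide. Ring C closes as a lactone on union with the ring B acid, is opened by hydride and is reclosed as the cyclic ether. Ring E is then grown on ring D as a chromone, and ring F is added last.
Stereochemistry: C3 and C4 come from the isothiourea-catalysed union (shielded enolate face plus anti topicity). Flavanone C2 comes from a ligand-controlled rhodium 1,4-arylation, and no step after either event is epimerising.

Key step: step 10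

Assumption on catalyst sense: (2S,3R)-HyperBTM, which is (2S,3R)-3-isopropyl-2-phenyl-3,4-dihydro-2H-benzo[4,5]thiazolo[3,2-a]pyrimidine, is taken to leave open the enolate face that makes C3 R. (S)-MeO-F12-BIPHEP, which is (S)-(6,6'-dimethoxybiphenyl-2,2'-diyl)bis[bis(3,4,5-trifluorophenyl)phosphane], is taken to leave open the chromone face that makes flavanone C2 S. Both follow the accepted facial models, and both antipodes are available if a model reaction shows the opposite.
Assumption on rotamers: rotation about the bond between isoflavan C4 and ring D is taken to be fast at room temperature, so the two open positions of ring D count as equivalent and no atropisomers are carried.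
Design remark: the para oxygen of ring D travels as bromine until step 13. Electrophilic halogenation of a 3,5-dialkoxyphenol tends to go next to the free hydroxyl rather than between the two ethers, whereas 5-bromoresorcinol is expected to take iodine between its hydroxyl groups.
Abbreviation: "isoflavanyl" stands for the (3R,4S)-7-(benzyloxy)-3-[3-(benzyloxy)-2,4-dimethoxyphenyl]chroman-4-yl group.

Step 1
Reactants: 1 2,4-dihydroxybenzaldehyde
Product: 2 4-(benzyloxy)-2-hydroxybenzaldehyde
Conditions: BnBr (1.05 equiv), NaHCO3 (1.5 equiv), MeCN, 80 °C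
Reagents that add atoms: benzyl bromide, BrCc1ccccc1
Why: Williamson etherification with a weak base alkylates only the more acidic 4-OH, because the 2-OH is held in a hydrogen bond to the aldehyde.

Step 2
Reactants: 3 5-bromobenzene-1,3-diol
Product: 4 5-bromo-2-iodobenzene-1,3-diol
Conditions: I2 (1.0 equiv), NaHCO3 (1.1 equiv), THF/H2O, 0 °C → rt
Reagents that add atoms: iodine, [I][I]
Why: Electrophilic iodination of resorcinols in aqueous hydrogencarbonate is known to go to C2 between the two hydroxyl groups, and here the other positions are further crowded and deactivated by the neighbouring bromine, so the 1,2,3,5 pattern of ring D is fixed.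

Step 3
Reactants: 4 5-bromo-2-iodobenzene-1,3-diol
Product: 5 1,3-bis(benzyloxy)-5-bromo-2-iodobenzene
Conditions: BnBr (2.3 equiv), K2CO3 (3 equiv), DMF, rt
Reagents that add atoms: benzyl bromide, BrCc1ccccc1
Why: Double Williamson etherification of the two equivalent phenols, with both aryl halides inert to K2CO3 in DMF at room temperature.

Step 4
Reactants: 5 1,3-bis(benzyloxy)-5-bromo-2-iodobenzene; 2 4-(benzyloxy)-2-hydroxybenzaldehyde
Product: 8 rac-5-(benzyloxy)-2-{[2,6-bis(benzyloxy)-4-bromophenyl](hydroxy)methyl}phenol, via arylmagnesium chloride 6 (not isolated), via sodium phenolate 7 (not isolated)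
Conditions: 5, iPrMgCl·LiCl (1.1 equiv), THF, −15 → 0 °C; separately 2, NaH (1.05 equiv), THF, 0 °C; combine, 0 °C → rt; aq. NH4Cl
Reagents that add atoms: none
Why: Iodine–magnesium exchange is much faster at the carbon–iodine bond flanked by two coordinating benzyloxy groups than at the carbon–bromine bond, and the aryl Grignard reagent then adds 1,2 to the aldehyde of the preformed phenolate (Grignard addition); the carbinol centre forms racemic and is erased in step 5.

Step 5
Reactants: 8 rac-5-(benzyloxy)-2-{[2,6-bis(benzyloxy)-4-bromophenyl](hydroxy)methyl}phenol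
Product: 9 (6E)-3-(benzyloxy)-6-[2,6-bis(benzyloxy)-4-bromobenzylidene]cyclohexa-2,4-dien-1-one (ring A ortho-quinone methide)
Conditions: toluene, 4 Å molecular sieves, 100 °C, argon; crystallised with exclusion of moisture
Reagents that add atoms: none
Why: ortho-Hydroxybenzhydrols lose water thermally by 1,4-elimination through the hydrogen-bonded array; the vinylogous-ester benzyloxy group and the shielding di-ortho-substituted aryl group should make the quinone methide persistent, and the E isomer, with ring D turned away from the carbonyl oxygen, is the thermodynamic one.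

Step 6
Reactants: 10 2,6-dimethoxyphenol
Product: 11 2-(benzyloxy)-1,3-dimethoxybenzene
Conditions: BnBr (1.1 equiv), K2CO3 (2 equiv), DMF, 50 °C
Reagents that add atoms: benzyl bromide, BrCc1ccccc1
Why: Williamson etherification of the only phenol in the molecule.

Step 7
Reactants: 11 2-(benzyloxy)-1,3-dimethoxybenzene
Product: 12 2-(benzyloxy)-4-bromo-1,3-dimethoxybenzene
Conditions: NBS (1.0 equiv), MeCN, 0 °C → rt
Reagents that add atoms: N-bromosuccinimide, O=C1CCC(=O)N1Br
Why: Electrophilic aromatic bromination with NBS in acetonitrile attacks 1,2,3-trialkoxybenzenes at C4, para to an outer methoxy group, because the central alkoxy group is twisted out of conjugation, and this gives the substitution pattern of ring B.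

Step 8
Reactants: 12 2-(benzyloxy)-4-bromo-1,3-dimethoxybenzene
Product: 13 ethyl 2-[3-(benzyloxy)-2,4-dimethoxyphenyl]acetate
Conditions: BrZnCH2CO2Et (1.5 equiv, purchased solution), Pd2(dba)3 (2 mol%), XPhos (8 mol%), THF, 65 °C
Reagents that add atoms: ethyl 2-(bromozincio)acetate, CCOC(=O)C[Zn]Br
Why: Negishi-type coupling of a Reformatsky reagent (palladium-catalysed α-arylation of an ester zinc enolate) works on electron-rich ortho-substituted aryl bromides with a bulky biarylphosphine, and its near-neutral medium spares the benzyl ether.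

Step 9
Reactants: 13 ethyl 2-[3-(benzyloxy)-2,4-dimethoxyphenyl]acetate
Product: 14 2-[3-(benzyloxy)-2,4-dimethoxyphenyl]acetic acid (ring B acid)
Conditions: LiOH (3 equiv), THF/MeOH/H2O, rt; then 1 M HCl
Reagents that add atoms: lithium hydroxide, [Li+].[OH-]
Why: Saponification of an unhindered ethyl ester in a molecule that has no other base-labile group.

Step 10
Reactants: 9 (6E)-3-(benzyloxy)-6-[2,6-bis(benzyloxy)-4-bromobenzylidene]cyclohexa-2,4-dien-1-one; 14 2-[3-(benzyloxy)-2,4-dimethoxyphenyl]acetic acid
Product: 16 (3R,4S)-7-(benzyloxy)-3-[3-(benzyloxy)-2,4-dimethoxyphenyl]-4-[2,6-bis(benzyloxy)-4-bromophenyl]chroman-2-one (trans lactone), via mixed pivalic anhydride 15 (not isolated)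
Conditions: 14 (1.5 equiv), t-BuCOCl (1.5 equiv), iPr2NEt (1.5 equiv), CH2Cl2, 0 °C; then 9, (2S,3R)-HyperBTM (20 mol%), iPr2NEt (2.5 equiv), CH2Cl2, −20 °C → rt
Reagents that add atoms: none
Why: Pivaloyl chloride turns 14 into anhydride 15, which N-acylates the isothiourea, and iPr2NEt removes the acidic benzylic proton to give a (Z)-configured C1-ammonium enolate held coplanar with the catalyst by a 1,5-O···S contact. Its α-carbon (future C3) adds in Michael fashion to the exocyclic methide carbon of 9 (future C4), the only soft electrophilic site, and the recovery of ring A aromaticity drives this C3–C4 bond formation. The released phenoxide O1 then attacks the acyl ammonium carbonyl C2 in a 6-exo-trig lactonisation that closes ring C and frees the catalyst. The closest known reaction type is the isothiourea- or amidine-catalysed formal [4+2] union (Michael addition–lactonisation) of arylacetic-acid-derived ammonium enolates with isolable ortho-quinone methides to give 3,4-dihydrocoumarins. C3 (R) is set by the pseudoaxial 2-phenyl group of the catalyst, which blocks one enolate face, and C4 (S) follows from the relative topicity, because with the E-methide and ring D twisted out of plane by its two ortho benzyloxy groups the arrangement that places H3 rather than ring B in the gap between C4a and ring D is favoured and leads to the trans lactone. The step needs enolate-face and anti selectivity; any cis isomer has the same C3 but the opposite C4, so it is removed by chromatography or crystallisation and never epimerised, since epimerisation would bring the enantiomer of 16 into the material.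

Step 11
Reactants: 16 trans lactone
Product: 17 (2R,3S)-3-[4-(benzyloxy)-2-hydroxyphenyl]-2-[3-(benzyloxy)-2,4-dimethoxyphenyl]-3-[2,6-bis(benzyloxy)-4-bromophenyl]propan-1-ol
Conditions: LiAlH4 (2 equiv), THF, −10 → 0 °C; aq. potassium sodium tartrate
Reagents that add atoms: none
Why: Hydride reduction of the aryl ester to the primary alcohol and phenol is far faster than enolisation at low temperature, leaves the aryl bromide and the ethers alone at 0 °C, and removes the acidity of C3–H so that the C3/C4 relation is fixed from here on.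

Step 12
Reactants: 17 (2R,3S)-phenol-alcohol
Product: 18 (3R,4S)-7-(benzyloxy)-3-[3-(benzyloxy)-2,4-dimethoxyphenyl]-4-[2,6-bis(benzyloxy)-4-bromophenyl]chromane
Conditions: PPh3, DIAD (1.3 equiv each), THF, 0 °C → rt
Reagents that add atoms: none
Why: Intramolecular Mitsunobu etherification, well tried for isoflavans, lets the only phenol (O1) displace the activated primary alcohol at C2 in a 6-exo-tet closure of ring C, and since C2 is a CH2 group neither C3 nor C4 is touched.

Step 13
Reactants: 18 isoflavan bromide
Product: 19 3,5-bis(benzyloxy)-4-isoflavanylphenol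
Conditions: Pd2(dba)3 (2 mol%), t-BuXPhos (8 mol%), KOH (4 equiv), 1,4-dioxane/H2O, 100 °C, argon; then 1 M HCl
Reagents that add atoms: potassium hydroxide, [K+].[OH-]
Why: Palladium-catalysed hydroxylation of an aryl bromide (carbon–oxygen coupling of Buchwald–Hartwig type with hydroxide) is reliable for bromides flanked by two hydrogens, and the substrate offers only ethers and non-acidic C–H bonds to hot KOH.

Step 14
Reactants: 19 3,5-bis(benzyloxy)-4-isoflavanylphenol
Product: 20 3,5-bis(benzyloxy)-2-iodo-4-isoflavanylphenol
Conditions: NIS (1.0 equiv), CH2Cl2, −20 → 0 °C, dark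
Reagents that add atoms: N-iodosuccinimide, O=C1CCC(=O)N1I
Why: Electrophilic aromatic iodination goes to ring D alone, because it is the only free phenol and carries three oxygen donors; its two open positions are both ortho to the hydroxyl and equivalent, and one equivalent of reagent at low temperature limits double iodination.

Step 15
Reactants: 20 3,5-bis(benzyloxy)-2-iodo-4-isoflavanylphenol
Product: 22 1-[2,4-bis(benzyloxy)-6-hydroxy-3-isoflavanylphenyl]ethan-1-one, via enol ether 21 (not isolated)
Conditions: CH2=C(OEt)SnBu3 (1.5 equiv), PdCl2(PPh3)2 (5 mol%), 1,4-dioxane, 100 °C; then 1 M HCl, THF, rt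
Reagents that add atoms: tributyl(1-ethoxyvinyl)stannane, CCCC[Sn](CCCC)(CCCC)C(=C)OCC; water, O
Why: Stille coupling with a masked acetyl anion followed by mild hydrolysis of the enol ether places the methyl ketone exactly ortho to the phenol under conditions that spare the benzyl ethers, which a Lewis-acid Fries or Friedel–Crafts acylation would not.

Step 16
Reactants: 22 1-[2,4-bis(benzyloxy)-6-hydroxy-3-isoflavanylphenyl]ethan-1-one
Product: 24 5,7-bis(benzyloxy)-6-isoflavanyl-4H-chromen-4-one, via enaminone 23 (not isolated)
Conditions: Me2NCH(OMe)2 (3 equiv), toluene, 100 °C; evaporate; then conc. HCl, CH2Cl2, 40 °C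
Reagents that add atoms: N,N-dimethylformamide dimethyl acetal, COC(OC)N(C)C
Why: This is the standard enaminone route to chromones: the methyl ketone condenses with the amide acetal, and under acid the phenol oxygen adds to the β-carbon (6-endo-trig) and expels dimethylamine, which closes ring E through the para oxygen of ring D and so fixes the 6-linkage.

Step 17
Reactants: 24 5,7-bis(benzyloxy)-6-isoflavanyl-4H-chromen-4-one; 25 4-(benzyloxy)phenylboronic acid
Product: 26 (2S)-5,7-bis(benzyloxy)-2-[4-(benzyloxy)phenyl]-6-isoflavanylchroman-4-one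
Conditions: 25 (3 equiv), [Rh(OH)(cod)]2 (2.5 mol%), (S)-MeO-F12-BIPHEP (5.5 mol%), CH2Cl2/H2O, 25 °C
Reagents that add atoms: none
Why: Rhodium-catalysed asymmetric 1,4-addition of arylboronic acids (Hayashi–Miyaura reaction) to chromones is an established entry to flavanones; the aryl-rhodium species inserts into C2=C3 from the face left open by the (S)-bisphosphine, which sets flavanone C2 as S under catalyst control because the isoflavan stereocentres are remote, and protonation of the rhodium enolate in a near-neutral medium avoids ring opening.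

Step 18
Reactants: 26 (2S)-5,7-bis(benzyloxy)-2-[4-(benzyloxy)phenyl]-6-isoflavanylchroman-4-one
Product: 27 (2S)-5,7-dihydroxy-6-[(3R,4S)-7-hydroxy-3-(3-hydroxy-2,4-dimethoxyphenyl)chroman-4-yl]-2-(4-hydroxyphenyl)chroman-4-one (target)
Conditions: H2 (1 atm), 10% Pd/C, THF/MeOH, rt
Reagents that add atoms: none
Why: Hydrogenolysis of the five aryl benzyl ethers over palladium on carbon is neutral and mild, so the methyl ethers, the ketone and all three stereocentres (flavanone C2 is labile only to base) should survive.

Compound list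
1 | 2,4-dihydroxybenzaldehyde | O=Cc1ccc(O)cc1O | starting material
2 | 4-(benzyloxy)-2-hydroxybenzaldehyde | O=Cc1ccc(OCc2ccccc2)cc1O | intermediate
3 | 5-bromobenzene-1,3-diol (5-bromoresorcinol) | Oc1cc(O)cc(Br)c1 | starting material
4 | 5-bromo-2-iodobenzene-1,3-diol | Oc1cc(Br)cc(O)c1I | intermediate
5 | 1,3-bis(benzyloxy)-5-bromo-2-iodobenzene | Ic1c(OCc2ccccc2)cc(Br)cc1OCc1ccccc1 | intermediate
6 | [2,6-bis(benzyloxy)-4-bromophenyl]magnesium chloride (formed in the flask) | Cl[Mg]c1c(OCc2ccccc2)cc(Br)cc1OCc1ccccc1 | intermediate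
7 | sodium 5-(benzyloxy)-2-formylphenolate (formed in the flask) | [Na+].[O-]c1cc(OCc2ccccc2)ccc1C=O | intermediate
8 | rac-5-(benzyloxy)-2-{[2,6-bis(benzyloxy)-4-bromophenyl](hydroxy)methyl}phenol | OC(c1ccc(OCc2ccccc2)cc1O)c1c(OCc2ccccc2)cc(Br)cc1OCc1ccccc1 | intermediate
9 | (6E)-3-(benzyloxy)-6-[2,6-bis(benzyloxy)-4-bromobenzylidene]cyclohexa-2,4-dien-1-one | O=C1C=C(OCc2ccccc2)C=C/C1=C\c1c(OCc2ccccc2)cc(Br)cc1OCc1ccccc1 | intermediate
10 | 2,6-dimethoxyphenol | COc1cccc(OC)c1O | starting material
11 | 2-(benzyloxy)-1,3-dimethoxybenzene | COc1cccc(OC)c1OCc1ccccc1 | intermediate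
12 | 2-(benzyloxy)-4-bromo-1,3-dimethoxybenzene | COc1ccc(Br)c(OC)c1OCc1ccccc1 | intermediate
13 | ethyl 2-[3-(benzyloxy)-2,4-dimethoxyphenyl]acetate | CCOC(=O)Cc1ccc(OC)c(OCc2ccccc2)c1OC | intermediate
14 | 2-[3-(benzyloxy)-2,4-dimethoxyphenyl]acetic acid | COc1ccc(CC(=O)O)c(OC)c1OCc1ccccc1 | intermediate
15 | 2-[3-(benzyloxy)-2,4-dimethoxyphenyl]acetic pivalic anhydride (formed in the flask) | COc1ccc(CC(=O)OC(=O)C(C)(C)C)c(OC)c1OCc1ccccc1 | intermediate
16 | (3R,4S)-7-(benzyloxy)-3-[3-(benzyloxy)-2,4-dimethoxyphenyl]-4-[2,6-bis(benzyloxy)-4-bromophenyl]chroman-2-one (trans) | COc1ccc([C@@H]2C(=O)Oc3cc(OCc4ccccc4)ccc3[C@H]2c2c(OCc3ccccc3)cc(Br)cc2OCc2ccccc2)c(OC)c1OCc1ccccc1 | intermediate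
17 | (2R,3S)-3-[4-(benzyloxy)-2-hydroxyphenyl]-2-[3-(benzyloxy)-2,4-dimethoxyphenyl]-3-[2,6-bis(benzyloxy)-4-bromophenyl]propan-1-ol | COc1ccc([C@H](CO)[C@@H](c2ccc(OCc3ccccc3)cc2O)c2c(OCc3ccccc3)cc(Br)cc2OCc2ccccc2)c(OC)c1OCc1ccccc1 | intermediate
18 | (3R,4S)-7-(benzyloxy)-3-[3-(benzyloxy)-2,4-dimethoxyphenyl]-4-[2,6-bis(benzyloxy)-4-bromophenyl]chromane | COc1ccc([C@@H]2COc3cc(OCc4ccccc4)ccc3[C@H]2c2c(OCc3ccccc3)cc(Br)cc2OCc2ccccc2)c(OC)c1OCc1ccccc1 | intermediate
19 | 3,5-bis(benzyloxy)-4-isoflavanylphenol | COc1ccc([C@@H]2COc3cc(OCc4ccccc4)ccc3[C@H]2c2c(OCc3ccccc3)cc(O)cc2OCc2ccccc2)c(OC)c1OCc1ccccc1 | intermediate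
20 | 3,5-bis(benzyloxy)-2-iodo-4-isoflavanylphenol | Ic1c(O)cc(OCc2ccccc2)c([C@@H]2c3ccc(OCc4ccccc4)cc3OC[C@H]2c2ccc(OC)c(OCc3ccccc3)c2OC)c1OCc1ccccc1 | intermediate
21 | 3,5-bis(benzyloxy)-2-(1-ethoxyvinyl)-4-isoflavanylphenol (formed in the flask) | COc1ccc([C@@H]2COc3cc(OCc4ccccc4)ccc3[C@H]2c2c(OCc3ccccc3)cc(O)c(C(=C)OCC)c2OCc2ccccc2)c(OC)c1OCc1ccccc1 | intermediate
22 | 1-[2,4-bis(benzyloxy)-6-hydroxy-3-isoflavanylphenyl]ethan-1-one | COc1ccc([C@@H]2COc3cc(OCc4ccccc4)ccc3[C@H]2c2c(OCc3ccccc3)cc(O)c(C(C)=O)c2OCc2ccccc2)c(OC)c1OCc1ccccc1 | intermediate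
23 | (E)-1-[2,4-bis(benzyloxy)-6-hydroxy-3-isoflavanylphenyl]-3-(dimethylamino)prop-2-en-1-one (formed in the flask) | COc1ccc([C@@H]2COc3cc(OCc4ccccc4)ccc3[C@H]2c2c(OCc3ccccc3)cc(O)c(C(=O)/C=C/N(C)C)c2OCc2ccccc2)c(OC)c1OCc1ccccc1 | intermediate
24 | 5,7-bis(benzyloxy)-6-isoflavanyl-4H-chromen-4-one | COc1ccc([C@@H]2COc3cc(OCc4ccccc4)ccc3[C@H]2c2c(OCc3ccccc3)cc3OC=CC(=O)c3c2OCc2ccccc2)c(OC)c1OCc1ccccc1 | intermediate
25 | 4-(benzyloxy)phenylboronic acid | OB(O)c1ccc(OCc2ccccc2)cc1 | starting material
26 | (2S)-5,7-bis(benzyloxy)-2-[4-(benzyloxy)phenyl]-6-isoflavanylchroman-4-one | COc1ccc([C@@H]2COc3cc(OCc4ccccc4)ccc3[C@H]2c2c(OCc3ccccc3)cc3c(c2OCc2ccccc2)C(=O)C[C@@H](c2ccc(OCc4ccccc4)cc2)O3)c(OC)c1OCc1ccccc1 | intermediate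
27 | (2S)-5,7-dihydroxy-6-[(3R,4S)-7-hydroxy-3-(3-hydroxy-2,4-dimethoxyphenyl)chroman-4-yl]-2-(4-hydroxyphenyl)chroman-4-one | COc1ccc([C@@H]2COc3cc(O)ccc3[C@H]2c2c(O)cc3c(c2O)C(=O)C[C@@H](c2ccc(O)cc2)O3)c(OC)c1O | target

Total step count: 18.
Longest linear sequence: 13 steps (steps 2, 3, 4, 5, 10 to 18; the ring B branch, steps 6 to 9 followed by 10 to 18, is equally long).

Steps most likely to fail

1. Step 10. Carbon–carbon bond formation at the doubly flanked methide carbon may be slow. Above all, the relative topicity may reverse: a compact endo-type arrangement that stacks ring B under the quinone methide would put the two aryl groups cis. The fallback sets out again from 9 and 14 but uses the antipodal catalyst (2R,3S)-HyperBTM. A cis-selective union then gives the cis lactone (3S,4S)-7-(benzyloxy)-3-[3-(benzyloxy)-2,4-dimethoxyphenyl]-4-[2,6-bis(benzyloxy)-4-bromophenyl]chroman-2-one F1, which already carries the correct C4. The minor trans isomer formed with this catalyst is the enantiomer of 16 and is removed first. F1 is then equilibrated with DBU (0.2 equiv) in THF at room temperature, where the acidic C3–H epimerises to the thermodynamically preferred trans arrangement. In this variant C4 comes from catalyst control and C3 from substrate-controlled equilibration. The route is rejoined at 16.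

2. Step 5. Rehydration to the benzhydrol, self-addition of the quinone methide or decomposition during isolation may prevent handling it as a pure compound. The fallback sets out from 8, which is treated with p-toluenesulfinic acid in CH2Cl2 at room temperature. Ionisation and capture should give the bench-stable sulfone 5-(benzyloxy)-2-{[2,6-bis(benzyloxy)-4-bromophenyl](tosyl)methyl}phenol F2. F2 is charged into the flask of step 10 with one further equivalent of base (Cs2CO3 or iPr2NEt). 1,4-Elimination of sulfinate then releases the quinone methide slowly, in the presence of the ammonium enolate and at a low stationary concentration. The route is rejoined at 9, now formed and consumed in the flask, and continues to 16.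

3. Step 17. Insertion into the electron-rich 5,7-dialkoxychromone may be sluggish and protodeboronation may compete. β-Elimination of the phenoxide from the rhodium enolate would erode the configuration at flavanone C2. The fallback sets out from 22, which undergoes Claisen–Schmidt condensation with 4-(benzyloxy)benzaldehyde (KOH, EtOH/THF, rt) to give the chalcone (E)-1-[2,4-bis(benzyloxy)-6-hydroxy-3-isoflavanylphenyl]-3-[4-(benzyloxy)phenyl]prop-2-en-1-one F3. Oxa-Michael closure with NaOAc in refluxing EtOH has no facial control and gives 26 together with its C2 epimer (2R)-5,7-bis(benzyloxy)-2-[4-(benzyloxy)phenyl]-6-isoflavanylchroman-4-one F4. Because the isoflavan part is a single enantiomer, these two are diastereomers and can be separated by chromatography. F4 is returned to the same basic medium, where it re-equilibrates through F3, and is recycled. The route is rejoined at 26.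

Further compounds
F1 | step 10 | (3S,4S)-7-(benzyloxy)-3-[3-(benzyloxy)-2,4-dimethoxyphenyl]-4-[2,6-bis(benzyloxy)-4-bromophenyl]chroman-2-one (cis lactone) | COc1ccc([C@H]2C(=O)Oc3cc(OCc4ccccc4)ccc3[C@H]2c2c(OCc3ccccc3)cc(Br)cc2OCc2ccccc2)c(OC)c1OCc1ccccc1
F2 | step 5 | rac-5-(benzyloxy)-2-{[2,6-bis(benzyloxy)-4-bromophenyl](tosyl)methyl}phenol | Cc1ccc(cc1)S(=O)(=O)C(c1ccc(OCc2ccccc2)cc1O)c1c(OCc2ccccc2)cc(Br)cc1OCc1ccccc1
F3 | step 17 | (E)-1-[2,4-bis(benzyloxy)-6-hydroxy-3-isoflavanylphenyl]-3-[4-(benzyloxy)phenyl]prop-2-en-1-one | COc1ccc([C@@H]2COc3cc(OCc4ccccc4)ccc3[C@H]2c2c(OCc3ccccc3)cc(O)c(C(=O)/C=C/c3ccc(OCc4ccccc4)cc3)c2OCc2ccccc2)c(OC)c1OCc1ccccc1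
F4 | step 17 | (2R)-5,7-bis(benzyloxy)-2-[4-(benzyloxy)phenyl]-6-isoflavanylchroman-4-one | COc1ccc([C@@H]2COc3cc(OCc4ccccc4)ccc3[C@H]2c2c(OCc3ccccc3)cc3c(c2OCc2ccccc2)C(=O)C[C@H](c2ccc(OCc4ccccc4)cc2)O3)c(OC)c1OCc1ccccc1
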